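## Retrosynthetic overview

1. Target 17 ⇒ prenyl ketone 16 by a closing Schenck ene reaction with singlet oxygen: the C9 hydrogens lie between C8=O and C10=C11, so O2 is taken up at C11 and the olefin moves to C9=C10 (E).
2. 16 ⇒ aldehyde 10 + tertiary prenyl boronate 13 (bond C8–C9): a one-flask linear prenylation/oxidation, the laboratory counterpart of the dimethylallyl transfer that makes this bond in the farnesyl chain.
3. Enabling feature: C8 is an aldehyde on the fully substituted oxirane carbon C7 (three-membered ring C7–C14–O), so it has no α-hydrogen and is activated by the ring oxygen. The cyclohexanone carbonyl C2 is walled in by quaternary oxirane carbon C3 and acyloxy carbon C1, and the gem-dimethyl end C11 leaves no E/Z issue.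
4. 10 ⇒ (R)-carvone, which supplies the carbocycle and C6. Order of ring formation: the C3–C4 oxirane first (hydroxyl-directed, cis to the C6 substituent), then C1–O (enolate hydroxylation, trans to C6), then the C7–C14 oxirane (Sharpless epoxidation of the allyl alcohol made by SeO2 oxidation of the isopropenyl methyl).
5. No protecting group is used; the hydroperoxide is made in the last step.

Key step: step 11

Numbering used: ring C1 (CH–O-acyl), C2 (C=O), C3 (C–CH3) and C4 (CH) carrying the ring oxirane, C5 (CH2), C6 (CH); side chain C7 (oxirane carbon, oxirane CH2 = C14), C8 (C=O), C9=C10, C11 (C(CH3)2OOH). In this numbering the target is 1S,3S,4S,6R,7R.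

Remark: carbonate 12 is made rather than bought. The C7 descriptor changes from S (in 9) to R (from 10 on) only because the CIP priority of C8 changes; the configuration itself is not altered.

## Route

Step 1
Reactants: 1 (R)-(−)-carvone
Product: 2 (1R,5R)-cis-carveol (OH cis to isopropenyl)
Conditions: NaBH4, CeCl3·7H2O, MeOH, −78 → 0 °C
Reagents that add atoms: none
Why: Luche reduction gives clean 1,2-reduction of the enone, and axial hydride delivery should place the new hydroxyl pseudo-equatorial, cis to the isopropenyl group.

Step 2
Reactants: 2 (1R,5R)-cis-carveol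
Product: 3 epoxy alcohol with oxirane O, OH and isopropenyl all on one ring face
Conditions: VO(acac)2 (2 mol %), t-BuOOH (decane), CH2Cl2, 0 °C → rt
Reagents that add atoms: tert-butyl hydroperoxide, CC(C)(C)OO
Why: Vanadium-catalysed hydroxyl-directed epoxidation delivers oxygen to the ring olefin from the face of the OH group, setting C3 and C4 with the oxirane cis to the C6 substituent (the face that Weitz–Scheffer epoxidation of carvone does not give) and leaving the isopropenyl olefin untouched.

Step 3
Reactants: 3 epoxy alcohol
Product: 4 cis-carvone oxide, (1S,4R,6S)-1-methyl-4-(prop-1-en-2-yl)-7-oxabicyclo[4.1.0]heptan-2-one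
Conditions: Dess–Martin periodinane, pyridine, CH2Cl2, 0 °C → rt
Reagents that add atoms: none
Why: Dess–Martin oxidation converts the secondary epoxy alcohol into the α,β-epoxy ketone under buffered conditions without touching the stereocentres.

Step 4
Reactants: 4 cis-carvone oxide
Product: 6 α′-hydroxy epoxy ketone (C1–OH trans to isopropenyl and to the oxirane oxygen), via potassium enolate 5 (not isolated)
Conditions: KHMDS, THF, −78 °C; then 2-(phenylsulfonyl)-3-phenyloxaziridine, −78 °C; AcOH quench
Reagents that add atoms: 2-(phenylsulfonyl)-3-phenyloxaziridine, O=S(=O)(N1OC1c1ccccc1)c1ccccc1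
Why: The ketone can enolise only toward C1 because C3 is quaternary, and N-sulfonyloxaziridine hydroxylation of the enolate (Davis oxidation) should occur on the face opposite the adjacent C6 isopropenyl group and the oxirane, setting C1 trans to C6.

Step 5
Reactants: 6 α′-hydroxy epoxy ketone
Product: 7 isovalerate (3-methylbutanoate) of 6
Conditions: (i-BuCO)2O, Et3N, DMAP (cat.), CH2Cl2, 0 °C → rt
Reagents that add atoms: 3-methylbutanoic anhydride, CC(C)CC(=O)OC(=O)CC(C)C
Why: DMAP-catalysed acylation of the secondary α-ketol is fast under mild, chloride-free base, so C1 should not epimerise and the oxirane should not open.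

Step 6
Reactants: 7 isovalerate
Product: 8 allylic alcohol (isopropenyl methyl hydroxylated, a 2-substituted prop-2-en-1-ol)
Conditions: SeO2 (cat.), t-BuOOH, CH2Cl2, rt, stopped before full conversion
Reagents that add atoms: selenium dioxide, O=[Se]=O (catalytic oxygen carrier); tert-butyl hydroperoxide, CC(C)(C)OO (stoichiometric oxygen source)
Why: Selenium dioxide allylic oxidation (ene reaction then [2,3]-sigmatropic shift) should hydroxylate the methyl group of the only olefin in preference to the tertiary ring C–H, with the double bond returning to its place.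

Step 7
Reactants: 8 allylic alcohol
Product: 9 bis-epoxy alcohol (2-substituted oxiran-2-yl)methanol, C7 configured S
Conditions: Ti(Oi-Pr)4 (10 mol %), L-(+)-diisopropyl tartrate (13 mol %), t-BuOOH, 4 Å MS, CH2Cl2, −20 °C
Reagents that add atoms: tert-butyl hydroperoxide, CC(C)(C)OO
Why: Sharpless asymmetric epoxidation of the 2-substituted allyl alcohol with the L-(+)-tartrate catalyst should deliver oxygen to the face that gives the S-configured oxirane (as with 2-alkylallyl alcohols), setting quaternary C7 under reagent control while the ketone, ester and ring oxirane are inert.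

Step 8
Reactants: 9 bis-epoxy alcohol
Product: 10 bis-epoxy aldehyde (2-substituted oxirane-2-carbaldehyde)
Conditions: Dess–Martin periodinane, pyridine, CH2Cl2, 0 °C
Reagents that add atoms: none
Why: Dess–Martin oxidation of the primary epoxy alcohol gives the glycidic aldehyde, which cannot epimerise because C7 carries no hydrogen.

Step 9
Reactants: 11 prenol (3-methylbut-2-en-1-ol)
Product: 12 methyl 3-methylbut-2-en-1-yl carbonate
Conditions: ClCO2Me, pyridine, CH2Cl2, 0 °C
Reagents that add atoms: methyl chloroformate, COC(=O)Cl
Why: Acyl substitution at the chloroformate converts the primary allylic alcohol into the carbonate needed as leaving group for the copper-catalysed borylation.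

Step 10
Reactants: 12 methyl 3-methylbut-2-en-1-yl carbonate
Product: 13 4,4,5,5-tetramethyl-2-(2-methylbut-3-en-2-yl)-1,3,2-dioxaborolane (tertiary prenyl boronate)
Conditions: B2pin2, CuCl (5 mol %), SIMes·HCl (5 mol %), NaOt-Bu (10 mol %), THF, 0 °C → rt
Reagents that add atoms: bis(pinacolato)diboron, CC1(C)OB(OC1(C)C)B1OC(C)(C)C(C)(C)O1
Why: Copper-catalysed SN2′ allylic borylation (borylcupration with boron on the dimethyl-substituted carbon, then β-elimination of the carbonate) should give the tertiary allylboronate rather than the primary prenyl isomer.

Step 11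
Reactants: 10 bis-epoxy aldehyde; 13 tertiary prenyl boronate
Product: 16 prenyl ketone (β,γ-unsaturated ketone with C10=C11 olefin), via pinacol borate ester 14 (not isolated), via prenyl carbinol 15 (not isolated)
Conditions: 13 (1.5 equiv), CH2Cl2, rt; then H2O (1.5 equiv), pyridine, Dess–Martin periodinane, 0 °C → rt
Reagents that add atoms: none
Why: Boronate 13 binds the aldehyde oxygen and transfers its allyl group through a closed six-membered chair transition state, bonding its unsubstituted CH2 terminus to C8 with full allylic transposition, so that C8–C9 is formed and the olefin lands at C10=C11 as a dimethylvinyl group; borate ester 14 is then hydrolysed in the flask and carbinol 15 is oxidised by the periodinane to ketone 16. The closest known reaction types are the uncatalysed addition of α,α-disubstituted allyl pinacol boronates to aldehydes, which gives linear prenyl-type carbinols, and the Dess–Martin oxidation of homoallylic alcohols to β,γ-unsaturated ketones; together they mirror the dimethylallyl transfer that makes this bond in the farnesyl chain. No ring is closed in this step. The only new stereocentre, carbinol carbon C8, arises without control and is erased in the same flask, while C7 cannot epimerise because it carries no hydrogen and the gem-dimethyl terminus leaves no olefin geometry to control. The step needs chemoselectivity for C8 over the ring ketone C2 and the ester, and regioselectivity for the linear over the branched mode: pinacol allylboronates do not add to ketones or esters at room temperature, C2 is shielded by quaternary C3 and acyloxy-bearing C1 whereas C8 is activated by the oxirane oxygen, and the cyclic transition state allows bonding only at the CH2 terminus as long as 13 does not undergo 1,3-boron shift, which pinacol esters do only on heating. Both stages run under neutral or pyridine-buffered conditions, so the two α,β-epoxy carbonyl units and the α-acyloxy ketone are expected to survive.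

Step 12
Reactants: 16 prenyl ketone
Product: 17 target hydroperoxide CNP0131119.1
Conditions: O2, tetraphenylporphyrin (cat.), visible light (LED), CH2Cl2, −20 °C
Reagents that add atoms: dioxygen (as singlet oxygen), O=O
Why: In the Schenck ene reaction singlet oxygen should add to the electron-rich trisubstituted C10=C11 olefin, bond to C11 and abstract a C9 hydrogen activated by the C8 carbonyl, so the olefin shifts into conjugation as the E-enone (as in the photooxygenation of other β,γ-unsaturated ketones); no stereocentre is formed and no other olefin is present.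

## Compound list

1 | (R)-(−)-carvone, (5R)-2-methyl-5-(prop-1-en-2-yl)cyclohex-2-en-1-one | CC1=CC[C@H](CC1=O)C(C)=C | starting material
2 | (1R,5R)-cis-carveol (OH cis to isopropenyl) | C1[C@@H](O)C(C)=CC[C@H]1C(C)=C | intermediate
3 | 1-methyl-4-(prop-1-en-2-yl)-7-oxabicyclo[4.1.0]heptan-2-ol with oxirane O, OH and isopropenyl on the same face | C1[C@@H](O)[C@@]2(C)O[C@H]2C[C@H]1C(C)=C | intermediate
4 | cis-carvone oxide, (1S,4R,6S)-1-methyl-4-(prop-1-en-2-yl)-7-oxabicyclo[4.1.0]heptan-2-one (oxirane O cis to isopropenyl) | C1C(=O)[C@@]2(C)O[C@H]2C[C@H]1C(C)=C | intermediate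
5 | potassium enolate of 4 (C1=C2 enolate) | C1=C([O-])[C@@]2(C)O[C@H]2C[C@H]1C(C)=C.[K+] | intermediate
6 | α′-hydroxy ketone: 4 with OH at C1, trans to isopropenyl and to the oxirane O | O[C@@H]1C(=O)[C@@]2(C)O[C@H]2C[C@H]1C(C)=C | intermediate
7 | 3-methylbutanoate (isovalerate) of 6 | CC(C)CC(=O)O[C@@H]1C(=O)[C@@]2(C)O[C@H]2C[C@H]1C(C)=C | intermediate
8 | allylic alcohol: 7 with the isopropenyl CH3 converted to CH2OH | CC(C)CC(=O)O[C@@H]1C(=O)[C@@]2(C)O[C@H]2C[C@H]1C(=C)CO | intermediate
9 | bis-epoxy alcohol: the 2-substituted (oxiran-2-yl)methanol from 8, C7 configured S | CC(C)CC(=O)O[C@@H]1C(=O)[C@@]2(C)O[C@H]2C[C@H]1[C@]1(CO)CO1 | intermediate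
10 | bis-epoxy aldehyde: the 2-substituted oxirane-2-carbaldehyde (C8 = CHO) | CC(C)CC(=O)O[C@@H]1C(=O)[C@@]2(C)O[C@H]2C[C@H]1[C@]1(C=O)CO1 | intermediate
11 | prenol, 3-methylbut-2-en-1-ol | CC(C)=CCO | starting material
12 | methyl 3-methylbut-2-en-1-yl carbonate | COC(=O)OCC=C(C)C | intermediate
13 | 4,4,5,5-tetramethyl-2-(2-methylbut-3-en-2-yl)-1,3,2-dioxaborolane | C=CC(C)(C)B1OC(C)(C)C(C)(C)O1 | intermediate
14 | pinacol borate ester of carbinol 15 (C8–O–B, both C8 epimers) | CC(C)CC(=O)O[C@@H]1C(=O)[C@@]2(C)O[C@H]2C[C@H]1[C@]1(C(CC=C(C)C)OB2OC(C)(C)C(C)(C)O2)CO1 | intermediate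
15 | prenyl carbinol (C8–OH, both epimers; C10=C11 olefin) | CC(C)CC(=O)O[C@@H]1C(=O)[C@@]2(C)O[C@H]2C[C@H]1[C@]1(C(O)CC=C(C)C)CO1 | intermediate
16 | prenyl ketone (C8=O, C9H2, C10=C11) | CC(C)CC(=O)O[C@@H]1C(=O)[C@@]2(C)O[C@H]2C[C@H]1[C@]1(C(=O)CC=C(C)C)CO1 | intermediate
17 | CNP0131119.1 (1S,3S,4S,6R,7R; E-enone, tertiary hydroperoxide) | CC(C)CC(=O)O[C@@H]1C(=O)[C@@]2(C)O[C@H]2C[C@H]1[C@]1(C(=O)/C=C/C(C)(C)OO)CO1 | target

## Summary

Total step count: 12. Longest linear sequence: 10 steps (steps 1–8, 11, 12).

Steps most likely to fail:

1. Step 11. The crowded tertiary boronate may add too slowly to the aldehyde on the quaternary oxirane carbon, or it may isomerise by 1,3-boron shift to the primary prenyl boronate and then deliver the branched adduct bonded through C11. Fallback: the five carbons would be brought in as three plus two. From aldehyde 10, addition of commercial allylboronic acid pinacol ester (unhindered, no regiochemical issue) would give the allyl carbinol F1. Cross-metathesis of F1 with excess 2-methylbut-2-ene (second-generation ruthenium carbene, CH2Cl2, 40 °C) would turn the vinyl end into the dimethylvinyl group and give carbinol 15, which is oxidised with Dess–Martin periodinane and rejoins the route at 16.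

2. Step 12. Hydrogen abstraction may occur from a methyl group on C11 instead of from C9, giving the regioisomeric secondary hydroperoxide with an isopropenyl end, or the β,γ-unsaturated ketone may drift into conjugation before it reacts. Fallback: the peroxide would be installed by metal-hydride hydrogen atom transfer instead of an ene reaction. From aldehyde 10, addition of the (E)-dienylzinc reagent made from 2-methylbut-1-en-3-yne (Cp2Zr(H)Cl, then Me2Zn) would give the dienyl carbinol F2, and Dess–Martin oxidation the dienone F3. Cobalt-catalysed hydroperoxysilylation (Co(thd)2, O2, Et3SiH; Mukaiyama–Isayama conditions) should deliver hydrogen to the terminal CH2 and capture O2 at the tertiary carbon C11 with the enone kept in conjugation, giving the triethylsilyl peroxide F4. Desilylation with HF·pyridine in THF at 0 °C comes back to the route at 17.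

3. Step 6. The allylic oxidation may run on to the enal or stall at low conversion. Fallback: the oxygen would be introduced by substitution instead of by selenium. From 7, ene-type chlorination of the isopropenyl group with hypochlorous acid (Ca(OCl)2, CO2, CH2Cl2–H2O, 0 °C) would give the allylic chloride F5. Displacement with sodium formate (Bu4NI cat., DMF, rt) would give the allylic formate F6, and selective methanolysis of the formate (NaHCO3, MeOH, 0 °C) comes back to the route at 8.

Further compounds
F1 | step 11 | allyl carbinol (C8–OH, terminal vinyl) | CC(C)CC(=O)O[C@@H]1C(=O)[C@@]2(C)O[C@H]2C[C@H]1[C@]1(C(O)CC=C)CO1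
F2 | step 12 | dienyl carbinol (C8–OH, E-C9=C10, isopropenyl end) | CC(C)CC(=O)O[C@@H]1C(=O)[C@@]2(C)O[C@H]2C[C@H]1[C@]1(C(O)/C=C/C(C)=C)CO1
F3 | step 12 | dienone (C8=O, E-C9=C10, isopropenyl end) | CC(C)CC(=O)O[C@@H]1C(=O)[C@@]2(C)O[C@H]2C[C@H]1[C@]1(C(=O)/C=C/C(C)=C)CO1
F4 | step 12 | triethylsilyl peroxide of the target | CC(C)CC(=O)O[C@@H]1C(=O)[C@@]2(C)O[C@H]2C[C@H]1[C@]1(C(=O)/C=C/C(C)(C)OO[Si](CC)(CC)CC)CO1
F5 | step 6 | allylic chloride (isopropenyl CH3 converted to CH2Cl) | CC(C)CC(=O)O[C@@H]1C(=O)[C@@]2(C)O[C@H]2C[C@H]1C(=C)CCl
F6 | step 6 | allylic formate | CC(C)CC(=O)O[C@@H]1C(=O)[C@@]2(C)O[C@H]2C[C@H]1C(=C)COC=O
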